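## Retrosynthetic overview

- Feature: C10, the quaternary carbon shared by rings A and B, carries the C20 formyl group beside C1, C5 and C9. This marks a one-carbon ring contraction, so ring A is made last from a seven-membered homo-ring A (C10, C20, C1–C5) whose 10β,20β-epoxide shifts C1 from C20 to C10.
- The epoxide comes from the C10=C20 cycloheptene by epoxidation directed by a β-hydroxyl on C8. The cycloheptene comes from ring-closing metathesis of a C10 methylidene with a pentenyl chain on C4.
- C4 and C5 are set on a cis-fused γ-lactone template (C19–O–C10) on ring B by two exo alkylations. Ring B, with C5 and C8 fixed, comes from Pd-catalysed desymmetrisation of meso cyclohex-2-ene-1,4-diyl diacetate, iodolactonisation and radical allylation at C9.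
- After the contraction: C8 ketone, equilibration of C9, methylenation. The allyl group is cut to the C12 iodide, which alkylates a phenylthio lactone that is unmasked as the butenolide.
- Ring order: ring B, lactone template, homo-ring A (seven-membered), ring A by contraction, butenolide ring.

Key step: step 15

Numbering: labdane numbering (C1–C20) is used for all intermediates; α and β refer to the usual drawing with C20 on the β face.

Assumption: the (1S,2S)-ligand in step 2 is taken to ionise the acetate that leads to the enantiomer drawn for 5; if the sense is the reverse, the (1R,2R)-ligand is used and nothing else changes.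

## Route

Step 1
Reactants: 1 cyclohexa-1,3-diene
Product: 2 cis-cyclohex-2-ene-1,4-diyl diacetate (meso)
Conditions: Pd(OAc)2 (5 mol %), LiCl (cat.), LiOAc, p-benzoquinone, AcOH, 25 °C
Reagents that add atoms: acetic acid CC(=O)O
Why: Palladium-catalysed 1,4-diacetoxylation of a 1,3-diene; with catalytic chloride the second acetate attacks the π-allyl complex from outside, which should give the cis (meso) diacetate.

Step 2
Reactants: 2 cis-cyclohex-2-ene-1,4-diyl diacetate; 3 dimethyl malonate
Product: 5 dimethyl 2-(cis-4-acetoxycyclohex-2-en-1-yl)malonate (one enantiomer; malonate on C5; acetoxy on C8; both β), via sodium dimethyl malonate 4 (not isolated)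
Conditions: NaH, THF, 0 °C; then 2, [Pd(C3H5)Cl]2 (2.5 mol %), (1S,2S)-N,N′-bis[2-(diphenylphosphino)benzoyl]cyclohexane-1,2-diamine (7.5 mol %), CH2Cl2, 0 °C
Reagents that add atoms: none
Why: Tsuji–Trost asymmetric allylic alkylation as a desymmetrisation: the chiral ligand selects one enantiotopic acetate for ionisation and malonate attacks the allyl terminus remote from the remaining acetate anti to palladium, so C5 and C8 should be set cis in one enantiomer.

Step 3
Reactants: 5 dimethyl 2-(cis-4-acetoxycyclohex-2-en-1-yl)malonate
Product: 7 2-(cis-4-hydroxycyclohex-2-en-1-yl)acetic acid, via 2-(cis-4-hydroxycyclohex-2-en-1-yl)malonic acid 6 (not isolated)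
Conditions: LiOH, THF/H2O, 25 °C; HCl to pH 2; then pyridine, 110 °C
Reagents that add atoms: lithium hydroxide [Li+].[OH-]
Why: Saponification of the three esters followed by thermal decarboxylation of the malonic acid; no stereocentre is touched.

Step 4
Reactants: 7 2-(cis-4-hydroxycyclohex-2-en-1-yl)acetic acid
Product: 8 cis-fused iodolactone 6-hydroxy-7-iodohexahydro-1-benzofuran-2(3H)-one (lactone O on C10 β; I on C9 α; OH on C8 β)
Conditions: I2, KI, NaHCO3, THF/H2O, 0 °C
Reagents that add atoms: iodine II
Why: Kinetic iodolactonisation: the carboxylate, tethered on the β face, opens the iodonium ion at C10 in the 5-exo mode, so the lactone should be cis-fused and iodine should sit on C9 trans to both oxygens (anti addition).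

Step 5
Reactants: 8 iodolactone
Product: 9 6-(tert-butyldimethylsilyloxy)-7-iodohexahydro-1-benzofuran-2(3H)-one (same configuration)
Conditions: t-BuMe2SiCl, imidazole, DMF, 25 °C
Reagents that add atoms: tert-butyldimethylsilyl chloride CC(C)(C)[Si](C)(C)Cl
Why: Silylation of the C8 hydroxyl under weakly basic conditions, which should not close the trans-iodohydrin to an epoxide.

Step 6
Reactants: 9 silylated iodolactone; 10 allyltributylstannane
Product: 11 7-allyl-6-(tert-butyldimethylsilyloxy)hexahydro-1-benzofuran-2(3H)-one (allyl on C9 α)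
Conditions: AIBN (cat.), benzene, 80 °C
Reagents that add atoms: none
Why: Keck radical allylation: the C9 radical should be trapped on the face anti to both flanking C–O bonds, so the allyl group enters α; C9 is corrected in step 23.

Step 7
Reactants: 11 allyl lactone
Product: 13 7-allyl-6-(tert-butyldimethylsilyloxy)-3-methylhexahydro-1-benzofuran-2(3H)-one (methyl exo), via lithium enolate of 11 12 (not isolated)
Conditions: LiN(iPr)2, THF, −78 °C; then MeI, −78 °C
Reagents that add atoms: iodomethane CI
Why: Lactone enolate alkylation; the methyl group should enter from the exo face, but this centre is re-enolised in step 8 and its configuration is not carried on.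

Step 8
Reactants: 13 methyl lactone; 14 5-iodopent-1-ene
Product: 16 7-allyl-6-(tert-butyldimethylsilyloxy)-3-methyl-3-(pent-4-en-1-yl)hexahydro-1-benzofuran-2(3H)-one (pentenyl exo and cis to H5; methyl endo), via lithium enolate of 13 15 (not isolated)
Conditions: LiN(iPr)2, THF, −78 °C; then 14, DMPU, −78 → 0 °C
Reagents that add atoms: none
Why: Second enolate alkylation of the cis-fused bicyclic lactone: the iodide should approach the convex face, away from ring B and its β-silyloxy group, which sets the quaternary C4 with the C3 chain trans to C6 and the methyl in the position that becomes 4α.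

Step 9
Reactants: 16 quaternary lactone
Product: 19 methyl 2-[3-allyl-4-(tert-butyldimethylsilyloxy)-2-oxocyclohexyl]-2-methylhept-6-enoate (C10 ketone; C19 methyl ester), via potassium hydroxy carboxylate 17 (not isolated), via hydroxy methyl ester 18 (not isolated)
Conditions: KOH, MeOH/H2O, 50 °C; then MeI, DMF, 25 °C; then Dess–Martin periodinane, pyridine, CH2Cl2, 0 °C
Reagents that add atoms: potassium hydroxide [K+].[OH-]; iodomethane CI
Why: Saponification, O-methylation of the carboxylate and Dess–Martin oxidation of the C10 carbinol before it can relactonise; all three operations are non-enolising, so C5 and C9 next to the new ketone should stay as they are.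

Step 10
Reactants: 19 keto ester
Product: 20 methyl 2-[3-allyl-4-(tert-butyldimethylsilyloxy)-2-methylidenecyclohexyl]-2-methylhept-6-enoate
Conditions: Cp2Ti(μ-Cl)(μ-CH2)AlMe2 (Tebbe reagent), pyridine, THF/toluene, −40 → 0 °C
Reagents that add atoms: Tebbe reagent C=[Ti](C1C=CC=C1)C1C=CC=C1.C[Al](C)Cl
Why: Tebbe methylenation: the non-basic titanium methylidene should convert the hindered, epimerisable ketone into the C10 methylidene at low temperature without touching the hindered ester or the α-stereocentres.

Step 11
Reactants: 20 methylidene triene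
Product: 21 bicyclic alkene (seven-membered ring C10=C20–C1–C2–C3–C4–C5 fused to ring B; 4α-CH3; 4β-CO2Me; 5α-H; 8β-OSiMe2tBu; 9α-allyl)
Conditions: RuCl2(=CHPh)(PCy3)(H2IMes) (second-generation Grubbs catalyst, 10 mol %), CH2Cl2 (2 mM), 40 °C
Reagents that add atoms: none
Why: Ring-closing metathesis: the alkylidene formed at the pentenyl terminus should close onto the 1,1-disubstituted C10 methylidene, helped by the quaternary C4 in the tether, to give the trisubstituted cycloheptene; the allyl group can only form a four- or ten-membered ring.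

Step 12
Reactants: 21 bicyclic alkene silyl ether
Product: 22 bicyclic alkene with free 8β-OH
Conditions: HF·pyridine, pyridine, THF, 0 → 25 °C
Reagents that add atoms: none
Why: Fluoride cleavage of the only silyl ether frees the C8 hydroxyl that directs the next step.

Step 13
Reactants: 22 homoallylic alcohol
Product: 23 10β,20β-epoxide of 22 (8β-OH retained)
Conditions: VO(acac)2 (5 mol %), t-BuOOH, CH2Cl2, 0 → 25 °C
Reagents that add atoms: tert-butyl hydroperoxide CC(C)(C)OO
Why: Vanadium-catalysed hydroxyl-directed epoxidation of a homoallylic alcohol: the β-oriented C8 alkoxide should carry the peroxide to the β face of C10=C20, while the allyl alkene, anti to the hydroxyl, is out of reach.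

Step 14
Reactants: 23 epoxy alcohol
Product: 24 10β,20β-epoxide with 8β-OSiEt3 (precursor of the key step)
Conditions: Et3SiCl, imidazole, DMAP (cat.), DMF, 25 °C
Reagents that add atoms: chlorotriethylsilane CC[Si](Cl)(CC)CC
Why: Silylation under basic conditions, which should leave the acid-sensitive trisubstituted epoxide intact; the syn hydroxyl cannot open the epoxide from the rear.

Step 15
Reactants: 24 epoxy silyl ether
Product: 25 trans-decalin aldehyde (10β-CHO; 4α-CH3; 4β-CO2Me; 5α-H; 8β-OSiEt3; 9α-allyl)
Conditions: MeAl(OAr)2 (Ar = 4-bromo-2,6-di-tert-butylphenyl; 2 equiv), CH2Cl2, −78 → −40 °C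
Reagents that add atoms: none
Why: The bulky aluminium Lewis acid binds the epoxide oxygen and ionises the tertiary C10–O bond, and the ring bond C20–C1 shifts to C10 while C20–O becomes the carbonyl group (Meinwald rearrangement; the closest known case is the contraction of 1-alkylcycloalkene oxides to quaternary aldehydes with aluminium aryloxides). Ring A (C1–C5, C10) is closed by this 1,2-alkyl shift, a contraction of the seven-membered ring, and not by cyclisation of a chain. The new stereocentre C10 is set by inversion: the leaving oxygen is β and axial on ring B, so C1 enters from the α side and becomes equatorial while C20 moves into the β-axial position, which gives the trans-decalin with the 10β-formyl group. The step needs migration of C1 and not of hydride, and no capture of the C10 cation; the bulky aluminium alkoxide on C20 should favour the rotamer that places C1 over the empty lobe. The C8 silyloxy group and the C19 ester lie on the β face and cannot reach C10 from the rear, and the α chain on C9 is kept as a hydrocarbon (allyl) so that no ether oxygen can intercept the cation.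

Step 16
Reactants: 25 aldehyde
Product: 26 1,3-dioxolane of 25 at C20
Conditions: (Me3SiOCH2)2, Me3SiOTf (5 mol %), CH2Cl2, −78 → −20 °C
Reagents that add atoms: 1,2-bis(trimethylsilyloxy)ethane C[Si](C)(C)OCCO[Si](C)(C)C
Why: Noyori acetalisation, the silyl triflate-catalysed exchange that should still work on a neopentyl aldehyde flanked by two syn-axial groups.

Step 17
Reactants: 26 allyl dioxolane
Product: 28 primary alcohol (C9–CH2CH2OH; C12 hydroxyl), via ozonide 27 (not isolated)
Conditions: O3, CH2Cl2, −78 °C; then NaBH4, MeOH, −78 → 0 °C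
Reagents that add atoms: ozone [O-][O+]=O
Why: Ozonolysis with reductive work-up: the allyl group is the only alkene left, and borohydride should reduce the ozonide to the C12 alcohol without touching the hindered ester.

Step 18
Reactants: 28 primary alcohol
Product: 29 primary iodide (C12–I)
Conditions: I2, PPh3, imidazole, CH2Cl2, 0 °C
Reagents that add atoms: iodine II
Why: Appel-type iodination of a primary alcohol under buffered conditions that the silyl ether and the acetal should tolerate.

Step 19
Reactants: 30 3-bromodihydrofuran-2(3H)-one; 31 thiophenol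
Product: 32 3-(phenylthio)dihydrofuran-2(3H)-one (racemic)
Conditions: Et3N, CH2Cl2, 0 → 25 °C
Reagents that add atoms: none
Why: SN2 displacement of the α-bromide by thiolate gives the masked butenolide unit.

Step 20
Reactants: 29 primary iodide; 32 3-(phenylthio)dihydrofuran-2(3H)-one
Product: 34 3-alkyl-3-(phenylthio)lactone (C12–C13 bond formed; both C13 epimers; 8β-OSiEt3), via lithium enolate of 32 33 (not isolated)
Conditions: 32, LiN(iPr)2, THF, −78 °C; then 29, HMPA, −78 → 25 °C
Reagents that add atoms: none
Why: Alkylation of the sulfur-stabilised lactone enolate with a primary iodide; the C13 centre is removed in step 25, so the epimer mixture is of no consequence.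

Step 21
Reactants: 34 silyl ether
Product: 35 8β-alcohol (C13 epimers)
Conditions: Bu4NF, THF, 0 °C
Reagents that add atoms: none
Why: Fluoride desilylation under basic conditions, chosen so that the freed syn-axial hydroxyl does not exchange with the neighbouring dioxolane.

Step 22
Reactants: 35 8β-alcohol
Product: 36 C8 ketone with the 9α side chain (C13 epimers)
Conditions: Dess–Martin periodinane, pyridine, CH2Cl2, 0 → 25 °C
Reagents that add atoms: none
Why: Dess–Martin oxidation of a secondary alcohol, which should be much faster than oxidation of the aryl sulfide.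

Step 23
Reactants: 36 C8 ketone (9α chain)
Product: 37 C8 ketone with the 9β side chain and 9α-H (C13 epimers)
Conditions: KOtBu (0.2 equiv), t-BuOH/THF, 25 °C
Reagents that add atoms: none
Why: Base-catalysed epimerisation through the C8 enolate: the axial α chain, syn-axial to H5 and H7, should move to the equatorial β position of the trans-decalin, which is the configuration of the target.

Step 24
Reactants: 37 C8 ketone (9β chain)
Product: 38 8(17)-methylidene compound (C13 epimers)
Conditions: Ph3PCH3Br, KN(SiMe3)2, THF, 0 → 25 °C
Reagents that add atoms: methyltriphenylphosphonium bromide C[P+](c1ccccc1)(c1ccccc1)c1ccccc1.[Br-]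
Why: Wittig methylenation of the ketone; the hindered methyl ester and the α-quaternary lactone should be much slower electrophiles, and C9 is already at its thermodynamic configuration.

Step 25
Reactants: 38 phenylthio lactone
Product: 40 butenolide with the C20 dioxolane, via sulfoxide 39 (not isolated)
Conditions: mCPBA (1.0 equiv), CH2Cl2, −78 °C; then toluene, 110 °C
Reagents that add atoms: none
Why: Sulfide oxidation followed by thermal syn-elimination of the sulfoxide towards the ring CH2 should give the conjugated α-alkylbutenolide; at −78 °C the sulfide should react far faster than the 1,1-disubstituted alkene.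

Step 26
Reactants: 40 dioxolane
Product: 41 CNP0175906.1 (target)
Conditions: TsOH·H2O (cat.), acetone/H2O, 40 °C
Reagents that add atoms: water O
Why: Acid-catalysed acetal hydrolysis, helped by relief of the 1,3-diaxial strain, under conditions mild enough for the exocyclic alkene and the butenolide.

## Compound list

1 | cyclohexa-1,3-diene | C1=CC=CCC1 | starting material
2 | cis-cyclohex-2-ene-1,4-diyl diacetate (meso) | CC(=O)O[C@H]1C=C[C@@H](OC(C)=O)CC1 | intermediate
3 | dimethyl malonate | COC(=O)CC(=O)OC | starting material
4 | sodium dimethyl malonate | [Na+].COC(=O)[CH-]C(=O)OC | intermediate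
5 | dimethyl 2-(cis-4-acetoxycyclohex-2-en-1-yl)malonate | COC(=O)C(C(=O)OC)[C@H]1C=C[C@@H](OC(C)=O)CC1 | intermediate
6 | 2-(cis-4-hydroxycyclohex-2-en-1-yl)malonic acid | OC(=O)C(C(O)=O)[C@H]1C=C[C@@H](O)CC1 | intermediate
7 | 2-(cis-4-hydroxycyclohex-2-en-1-yl)acetic acid | OC(=O)C[C@H]1C=C[C@@H](O)CC1 | intermediate
8 | cis-fused 6-hydroxy-7-iodohexahydro-1-benzofuran-2(3H)-one | O=C1C[C@@H]2CC[C@H](O)[C@@H](I)[C@@H]2O1 | intermediate
9 | 6-(tert-butyldimethylsilyloxy)-7-iodo lactone | O=C1C[C@@H]2CC[C@H](O[Si](C)(C)C(C)(C)C)[C@@H](I)[C@@H]2O1 | intermediate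
10 | allyltributylstannane | C=CC[Sn](CCCC)(CCCC)CCCC | starting material
11 | 7-allyl-6-(tert-butyldimethylsilyloxy) lactone | O=C1C[C@@H]2CC[C@H](O[Si](C)(C)C(C)(C)C)[C@@H](CC=C)[C@@H]2O1 | intermediate
12 | lithium enolate of 11 | [Li+].[O-]C1=C[C@@H]2CC[C@H](O[Si](C)(C)C(C)(C)C)[C@@H](CC=C)[C@@H]2O1 | intermediate
13 | 3-methyl lactone (methyl exo) | O=C1[C@@H](C)[C@@H]2CC[C@H](O[Si](C)(C)C(C)(C)C)[C@@H](CC=C)[C@@H]2O1 | intermediate
14 | 5-iodopent-1-ene | ICCCC=C | starting material
15 | lithium enolate of 13 | [Li+].[O-]C1=C(C)[C@@H]2CC[C@H](O[Si](C)(C)C(C)(C)C)[C@@H](CC=C)[C@@H]2O1 | intermediate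
16 | 3-methyl-3-(pent-4-en-1-yl) lactone (C4 quaternary) | O=C1[C@@](C)(CCCC=C)[C@@H]2CC[C@H](O[Si](C)(C)C(C)(C)C)[C@@H](CC=C)[C@@H]2O1 | intermediate
17 | potassium hydroxy carboxylate (opened lactone) | [K+].[O-]C(=O)[C@@](C)(CCCC=C)[C@@H]1CC[C@H](O[Si](C)(C)C(C)(C)C)[C@@H](CC=C)[C@@H]1O | intermediate
18 | hydroxy methyl ester | COC(=O)[C@@](C)(CCCC=C)[C@@H]1CC[C@H](O[Si](C)(C)C(C)(C)C)[C@@H](CC=C)[C@@H]1O | intermediate
19 | keto ester (C10 ketone) | COC(=O)[C@@](C)(CCCC=C)[C@@H]1CC[C@H](O[Si](C)(C)C(C)(C)C)[C@@H](CC=C)C1=O | intermediate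
20 | C10 methylidene ester | COC(=O)[C@@](C)(CCCC=C)[C@@H]1CC[C@H](O[Si](C)(C)C(C)(C)C)[C@@H](CC=C)C1=C | intermediate
21 | bicyclic C10=C20 alkene, 8β-OSiMe2tBu | COC(=O)[C@@]1(C)CCCC=C2[C@H](CC=C)[C@@H](O[Si](C)(C)C(C)(C)C)CC[C@@H]12 | intermediate
22 | bicyclic C10=C20 alkene, 8β-OH | COC(=O)[C@@]1(C)CCCC=C2[C@H](CC=C)[C@@H](O)CC[C@@H]12 | intermediate
23 | 10β,20β-epoxide, 8β-OH | COC(=O)[C@@]1(C)CCC[C@H]2O[C@]23[C@H](CC=C)[C@@H](O)CC[C@@H]13 | intermediate
24 | 10β,20β-epoxide, 8β-OSiEt3 (key-step precursor) | COC(=O)[C@@]1(C)CCC[C@H]2O[C@]23[C@H](CC=C)[C@@H](O[Si](CC)(CC)CC)CC[C@@H]13 | intermediate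
25 | trans-decalin 10β-aldehyde (key-step product) | CC[Si](CC)(CC)O[C@H]1CC[C@@H]2[C@](C=O)(CCC[C@]2(C)C(=O)OC)[C@@H]1CC=C | intermediate
26 | C20 dioxolane | CC[Si](CC)(CC)O[C@H]1CC[C@@H]2[C@](C3OCCO3)(CCC[C@]2(C)C(=O)OC)[C@@H]1CC=C | intermediate
27 | ozonide of 26 | CC[Si](CC)(CC)O[C@H]1CC[C@@H]2[C@](C3OCCO3)(CCC[C@]2(C)C(=O)OC)[C@@H]1CC1OCOO1 | intermediate
28 | C12 alcohol | CC[Si](CC)(CC)O[C@H]1CC[C@@H]2[C@](C3OCCO3)(CCC[C@]2(C)C(=O)OC)[C@@H]1CCO | intermediate
29 | C12 iodide | CC[Si](CC)(CC)O[C@H]1CC[C@@H]2[C@](C3OCCO3)(CCC[C@]2(C)C(=O)OC)[C@@H]1CCI | intermediate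
30 | 3-bromodihydrofuran-2(3H)-one | BrC1CCOC1=O | starting material
31 | thiophenol | Sc1ccccc1 | starting material
32 | 3-(phenylthio)dihydrofuran-2(3H)-one | O=C1OCCC1Sc1ccccc1 | intermediate
33 | lithium enolate of 32 | [Li+].[O-]C1=C(Sc2ccccc2)CCO1 | intermediate
34 | alkylated phenylthio lactone, 8β-OSiEt3 | CC[Si](CC)(CC)O[C@H]1CC[C@@H]2[C@](C3OCCO3)(CCC[C@]2(C)C(=O)OC)[C@@H]1CCC1(Sc3ccccc3)CCOC1=O | intermediate
35 | alkylated phenylthio lactone, 8β-OH | O[C@H]1CC[C@@H]2[C@](C3OCCO3)(CCC[C@]2(C)C(=O)OC)[C@@H]1CCC1(Sc3ccccc3)CCOC1=O | intermediate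
36 | C8 ketone, 9α side chain | O=C1CC[C@@H]2[C@](C3OCCO3)(CCC[C@]2(C)C(=O)OC)[C@@H]1CCC1(Sc3ccccc3)CCOC1=O | intermediate
37 | C8 ketone, 9β side chain | O=C1CC[C@@H]2[C@](C3OCCO3)(CCC[C@]2(C)C(=O)OC)[C@H]1CCC1(Sc3ccccc3)CCOC1=O | intermediate
38 | 8(17)-methylidene phenylthio lactone | C=C1CC[C@@H]2[C@](C3OCCO3)(CCC[C@]2(C)C(=O)OC)[C@H]1CCC1(Sc3ccccc3)CCOC1=O | intermediate
39 | sulfoxide of 38 | C=C1CC[C@@H]2[C@](C3OCCO3)(CCC[C@]2(C)C(=O)OC)[C@H]1CCC1(S(=O)c3ccccc3)CCOC1=O | intermediate
40 | butenolide with C20 dioxolane | C=C1CC[C@@H]2[C@](C3OCCO3)(CCC[C@]2(C)C(=O)OC)[C@H]1CCC1=CCOC1=O | intermediate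
41 | CNP0175906.1 | C=C1CC[C@@H]2[C@](C=O)(CCC[C@]2(C)C(=O)OC)[C@H]1CCC1=CCOC1=O | target

## Step count

Total step count: 26. Longest linear sequence: 25 steps (steps 1–18 and 20–26; step 19 makes the side reagent 32).

## Steps most likely to fail

1. Step 15. Hydride may migrate from C20 in place of the ring bond, or the C10 cation may lose a proton from C5 or C9 to give an allylic alcohol. The fallback changes the mechanism to a two-stage halohydrin contraction that needs the opposite epoxide. It sets out from 22 and returns at 25. Alcohol 22 is silylated (Et3SiCl, imidazole) to the triethylsilyl ether F1. With no free hydroxyl and with the axial silyloxy group on the β face, peracid epoxidation (mCPBA, NaHCO3) should give the α-epoxide F2. LiBr and HMPA in benzene at 80 °C then open F2 with bromide at C10 with inversion, and the bromohydrin alkoxide contracts with a second inversion (C1 displaces bromide from the α side), which should lead to aldehyde 25.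

2. Step 13. Oxygen may be delivered to the α face, or to the allyl alkene, if the vanadium alkoxide does not control the approach. The fallback replaces metal-directed delivery by an intramolecular cyclisation. It sets out from 22 and returns at 23. Alcohol 22 is converted (Boc2O, DMAP) into the tert-butyl carbonate F3. IBr at −80 °C should close the carbonate oxygen onto C10 from the β face to give the iodo cyclic carbonate F4 with iodine on C20. K2CO3 in MeOH cleaves the carbonate, and the C10 alkoxide displaces iodide to give epoxy alcohol 23.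

3. Step 11. The ruthenium alkylidene may fail to add to the hindered C10 methylidene, and the allyl group may then enter cross-metathesis and oligomerisation. The fallback avoids both the methylidene and the catalytic metathesis. It sets out from keto ester 19 and returns at 21, and makes no new compound (F0). Stoichiometric Mo(=CHCMe2Ph)(=N-2,6-iPr2C6H3)[OCMe(CF3)2]2 in benzene at 25 °C exchanges with the pentenyl terminus, and the new molybdenum alkylidene olefinates the C10 ketone in the ring (carbonyl–olefin metathesis), which should give cycloheptene 21 directly.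

## Further compounds

F1 | step 15 | triethylsilyl ether of 22 | COC(=O)[C@@]1(C)CCCC=C2[C@H](CC=C)[C@@H](O[Si](CC)(CC)CC)CC[C@@H]12
F2 | step 15 | 10α,20α-epoxide with 8β-OSiEt3 | COC(=O)[C@@]1(C)CCC[C@@H]2O[C@@]23[C@H](CC=C)[C@@H](O[Si](CC)(CC)CC)CC[C@@H]13
F3 | step 13 | tert-butyl carbonate of 22 | COC(=O)[C@@]1(C)CCCC=C2[C@H](CC=C)[C@@H](OC(=O)OC(C)(C)C)CC[C@@H]12
F4 | step 13 | iodo cyclic carbonate (C8–O–CO–O–C10; iodine on C20) | COC(=O)[C@@]1(C)CCC[C@H](I)[C@]23OC(=O)O[C@H]([C@H]2CC=C)CC[C@@H]13
F0 | step 11 | none | none
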